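**Retrosynthetic overview**

- Feature (briarane numbering: ring A = C1, C10–C14; ring B = C1–C10; lactone = C7, C8, C17, C19): ring B has only two unfunctionalised carbons, C3 and C4. C3 lies α to oxygenated C2, whose other neighbour C1 is quaternary, and C4 is allylic to the Z C5=C6 alkene. C3–C4 is therefore cut to a C2 keto sulfone carbanion and a Z-allylic bromide.
- Seco precursor: keto sulfone from a C2 aldehyde and lithiated methyl phenyl sulfone; lactone by oxidative lactonisation (C19 onto O7); C7 by chelation-controlled reduction of a Z-enone; C6–C7 by alkenyllithium attack on a dioxolanone; C8–C9 by aldol of a malate-derived tert-butyl dioxolanone with the ring A aldehyde. The C9 oxygen is carried as a silyl ether through the ring closure and acetylated together with C2 at the end.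
- Ring A: catalytic asymmetric Diels–Alder reaction (2-silyloxydiene plus formyl crotonate, sets C1/C10), Saegusa oxidation, triflate reduction to the 1,3-diene, cis-dihydroxylation (C11/C12).
- Ring order: ring A (step 2), lactone (step 23), ring B (step 29); then desulfonylation, C2 reduction, desilylation, bis-acetylation, acetonide removal.

Key step: step 29

Assumption: the (R)-oxazaborolidinium catalyst is taken to give the Diels–Alder adduct enantiomer drawn (the (S)-catalyst is used if the sense is opposite); the C11 methyl configuration written for the adduct is that of the formyl-exo transition state and is erased in step 6.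

**Route**

Step 1
Reactants: 1 pent-1-en-3-one
Product: 2 (Z)-3-(triisopropylsilyloxy)penta-1,3-diene
Conditions: i-Pr3SiOTf, Et3N, Et2O, 0 °C
Reagents that add atoms: triisopropylsilyl triflate CC(C)[Si](OS(=O)(=O)C(F)(F)F)(C(C)C)C(C)C
Why: Soft enolisation and O-silylation of the ethyl ketone gives the 2-silyloxydiene, the Z enol ether being favoured so that the methyl group sits outside in the s-cis diene.

Step 2
Reactants: 2 (Z)-3-(triisopropylsilyloxy)penta-1,3-diene; 3 ethyl (E)-3-methyl-4-oxobut-2-enoate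
Product: 4 ring A adduct (ethyl 6-formyl-2,6-dimethyl-3-(triisopropylsilyloxy)cyclohex-3-ene-1-carboxylate; formyl trans to ester; both methyls cis to ester)
Conditions: (R)-o-tolyl-CBS-oxazaborolidine/Tf2NH (20 mol %), CH2Cl2, −78 °C
Reagents that add atoms: none
Why: Lewis-acid-catalysed Diels–Alder reaction in which the oxazaborolidinium ion binds the formyl group of 3, so the nucleophilic methyl-bearing terminus of 2 bonds to the ester-bearing β-carbon (C10) and C14 to C1, the E geometry of 3 fixes the trans C2/C9 relationship, and the aryl group of the catalyst shields one enal face to set C1 and C10 absolutely.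

Step 3
Reactants: 4 ring A adduct
Product: 5 ring A primary alcohol (C2 CH2OH)
Conditions: NaBH4, EtOH/THF, −40 °C; AcOH quench
Reagents that add atoms: none
Why: Chemoselective borohydride reduction of the neopentyl aldehyde, the ester and the silyl enol ether being inert at low temperature, and the cold acidic quench suppresses lactonisation onto the trans ester.

Step 4
Reactants: 5 ring A primary alcohol
Product: 6 ring A C2 silyl ether (CH2OTBS)
Conditions: t-BuMe2SiCl, imidazole, DMF, 0 °C
Reagents that add atoms: tert-butyldimethylsilyl chloride CC(C)(C)[Si](C)(C)Cl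
Why: Standard silylation of a primary alcohol, run directly on crude 5 so that the hydroxy ester has no time to lactonise.

Step 5
Reactants: 6 ring A C2 silyl ether
Product: 7 ring A enone (C12 ketone; C13=C14)
Conditions: Pd(OAc)2 (10 mol %), O2 (1 atm), DMSO, 60 °C
Reagents that add atoms: none
Why: Saegusa–Ito oxidation, in which palladation of the regiodefined silyl enol ether at C13 and β-hydride elimination toward C14 give the enone, and quaternary C1 allows no other regioisomer.

Step 6
Reactants: 7 ring A enone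
Product: 9 ring A dienyl triflate (C11=C12 enol triflate; C13=C14), via potassium dienolate 8 (not isolated)
Conditions: KN(SiMe3)2, THF, −78 °C; then PhNTf2, −78 to 0 °C
Reagents that add atoms: N-phenyl-bis(trifluoromethanesulfonimide) O=S(=O)(N(c1ccccc1)S(=O)(=O)C(F)(F)F)C(F)(F)F
Why: Kinetic α′-deprotonation of the enone at C11 (γ-deprotonation is impossible at quaternary C1 and the ketone α-H is more acidic than the ester α-H) followed by O-triflation gives the cross-conjugated dienyl triflate and erases the C11 stereocentre.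

Step 7
Reactants: 9 ring A dienyl triflate
Product: 10 ring A diene (ethyl 6-(tert-butyldimethylsilyloxymethyl)-2,6-dimethylcyclohexa-2,4-diene-1-carboxylate)
Conditions: Pd(OAc)2 (5 mol %), PPh3, HCO2H, Et3N, DMF, 50 °C
Reagents that add atoms: none
Why: Palladium-catalysed formate reduction of an enol triflate (oxidative addition, hydride transfer from formate, reductive elimination) gives the 1,3-diene without touching the ester or the silyl ether.

Step 8
Reactants: 10 ring A diene
Product: 11 ring A cis-diol (C11 OH and C12 OH, both trans to the C10 ester)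
Conditions: OsO4 (5 mol %), NMO (1.1 equiv), acetone/H2O, 0 °C
Reagents that add atoms: osmium tetroxide O=[Os](=O)(=O)=O; N-methylmorpholine N-oxide C[N+]1([O-])CCOCC1; water O
Why: Catalytic cis-dihydroxylation of the more electron-rich trisubstituted C11=C12 bond, where allylic strain with the C11 methyl holds the C10 ester pseudoaxial so that it blocks the upper face and both hydroxyls enter anti to C9, while C13=C14 is shielded by the neopentyl C1.

Step 9
Reactants: 11 ring A cis-diol
Product: 12 ring A acetonide ester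
Conditions: Me2C(OMe)2, PPTS (cat.), CH2Cl2, rt
Reagents that add atoms: 2,2-dimethoxypropane COC(C)(C)OC
Why: Acid-catalysed transacetalisation converts the cis-1,2-diol into its isopropylidene acetal, which can only form on a cis diol.

Step 10
Reactants: 12 ring A acetonide ester
Product: 13 ring A C9 alcohol
Conditions: i-Bu2AlH (3 equiv), CH2Cl2, −78 to 0 °C
Reagents that add atoms: none
Why: Hydride reduction of the ethyl ester to the primary alcohol, with silyl ether, acetonide and alkene inert.

Step 11
Reactants: 13 ring A C9 alcohol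
Product: 14 ring A C9 aldehyde
Conditions: Dess–Martin periodinane, NaHCO3, CH2Cl2, 0 °C
Reagents that add atoms: none
Why: Dess–Martin oxidation under buffered non-basic conditions gives the aldehyde without epimerising C10.

Step 12
Reactants: 15 diethyl (S)-malate
Product: 17 diethyl (2S,3R)-2-hydroxy-3-methylbutanedioate, via dilithium alkoxide enolate 16 (not isolated)
Conditions: LiN(i-Pr)2 (2.2 equiv), THF, −78 to −20 °C; then MeI, −78 to 0 °C; then H2O
Reagents that add atoms: iodomethane CI
Why: Fráter–Seebach alkylation, in which the chelated dilithium alkoxide enolate is methylated anti to the alkoxide and so sets C17 relative to the malate carbinol (C8).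

Step 13
Reactants: 17 diethyl (2S,3R)-2-hydroxy-3-methylbutanedioate
Product: 18 (2S,3R)-2-hydroxy-3-methylbutanedioic acid
Conditions: LiOH, THF/H2O, 0 °C to rt; then HCl
Reagents that add atoms: lithium hydroxide [Li+].[OH-]
Why: Saponification of both esters, the carboxylates formed protecting C17 against epimerisation.

Step 14
Reactants: 18 (2S,3R)-2-hydroxy-3-methylbutanedioic acid
Product: 19 cis-dioxolanone acid (2-tert-butyl-1,3-dioxolan-4-one from the C7 acid and O8; side chain CH(CH3)CO2H)
Conditions: t-BuCHO, TsOH (cat.), H2SO4 (cat.), pentane, reflux, water separator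
Reagents that add atoms: pivalaldehyde CC(C)(C)C=O
Why: Acid-catalysed acetalisation of the α-hydroxy acid unit (self-regeneration of stereocentres), the cis-2,5-disubstituted five-membered dioxolanone being the thermodynamic product so that C8 fixes the new acetal centre.

Step 15
Reactants: 19 cis-dioxolanone acid
Product: 20 cis-dioxolanone alcohol (C19 CH2OH)
Conditions: BH3·SMe2, THF, 0 °C to rt; MeOH quench
Reagents that add atoms: none
Why: Borane reduces the free carboxylic acid through its acyloxyborane much faster than the dioxolanone carbonyl.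

Step 16
Reactants: 20 cis-dioxolanone alcohol
Product: 21 cis-dioxolanone C19 silyl ether
Conditions: t-BuMe2SiCl, imidazole, DMF, 0 °C
Reagents that add atoms: tert-butyldimethylsilyl chloride CC(C)(C)[Si](C)(C)Cl
Why: Silylation of the primary alcohol, done at once so that it cannot attack the dioxolanone carbonyl.

Step 17
Reactants: 22 prop-2-yn-1-ol
Product: 24 (Z)-3-iodo-2-methylprop-2-en-1-ol, via alkenylmagnesium bromide 23 (not isolated)
Conditions: MeMgBr (2.5 equiv), CuI (10 mol %), THF, −10 °C to rt; then I2, −78 to 0 °C; then H2O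
Reagents that add atoms: methylmagnesium bromide C[Mg]Br; iodine II
Why: Copper-catalysed anti-carbomagnesiation of the propargylic alkoxide places magnesium cis to CH2O through chelation, and iodinolysis with retention gives the Z iodoalkene.

Step 18
Reactants: 24 (Z)-3-iodo-2-methylprop-2-en-1-ol
Product: 25 (Z)-1-iodo-3-(4-methoxybenzyloxy)-2-methylprop-1-ene
Conditions: NaH, 4-MeOC6H4CH2Cl, Bu4NI (cat.), THF/DMF, 0 °C to rt
Reagents that add atoms: 4-methoxybenzyl chloride COc1ccc(CCl)cc1
Why: Williamson etherification of the primary allylic alkoxide, to which the vinyl iodide is inert.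

Step 19
Reactants: 21 cis-dioxolanone C19 silyl ether; 14 ring A C9 aldehyde
Product: 28 aldol product as C9 TBS ether (dioxolanone with quaternary C8), via lithium enolate 26 (not isolated), via lithium aldolate 27 (not isolated)
Conditions: LiN(SiMe3)2, THF, −78 °C; add 14, −78 °C; then t-BuMe2SiOTf, −78 to −40 °C
Reagents that add atoms: tert-butyldimethylsilyl triflate CC(C)(C)[Si](C)(C)OS(=O)(=O)C(F)(F)F
Why: Aldol addition of a tert-butyl dioxolanone enolate, in which the aldehyde attacks trans to the tert-butyl group so C8 forms with net retention, the ring forces O8 trans to the enolate oxygen so the Zimmerman–Traxler chair with ring A equatorial gives the 8,9-anti arrangement required at C9, and silylation of the aldolate in the same flask blocks retro-aldol.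

Step 20
Reactants: 25 (Z)-1-iodo-3-(4-methoxybenzyloxy)-2-methylprop-1-ene; 28 aldol product as C9 TBS ether
Product: 31 α-hydroxy Z-enone (C7 ketone; C8 OH), via alkenyllithium 29 (not isolated), via lithium hemiketal 30 (not isolated)
Conditions: 25, t-BuLi (2 equiv per iodide), Et2O, −78 °C; add 28 in THF, −78 °C; then H2O
Reagents that add atoms: none
Why: Iodine–lithium exchange with retention of the Z geometry and acyl substitution at the dioxolanone carbonyl, where the cyclic lithium hemiketal survives at −78 °C so only one addition occurs and work-up releases pivalaldehyde and the ketone.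

Step 21
Reactants: 31 α-hydroxy Z-enone
Product: 32 7,8-diol (C7 alcohol)
Conditions: Zn(BH4)2, Et2O, −40 to −20 °C
Reagents that add atoms: none
Why: Chelation-controlled reduction of an α-hydroxy ketone, in which zinc bridges O8 and the C7 carbonyl and hydride enters from the C17 side, away from the C9 branch carrying ring A, to give the 7,8-anti (7,9-syn) alcohol, 1,2-reduction of the enone being the normal course with Zn(BH4)2.

Step 22
Reactants: 32 7,8-diol
Product: 33 tetraol (C2, C7, C8 and C19 hydroxyls free; C9 OTBS kept)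
Conditions: HF·pyridine, pyridine, THF, 0 °C to rt
Reagents that add atoms: none
Why: Buffered fluoride cleaves the two primary silyl ethers much faster than the very hindered secondary C9 silyl ether, and acetonide and PMB ether are stable.

Step 23
Reactants: 33 tetraol
Product: 34 lactone aldehyde (C19–O7 lactone; C2 CHO; C8 OH)
Conditions: TEMPO (0.3 equiv), PhI(OAc)2 (4 equiv), CH2Cl2, rt
Reagents that add atoms: none
Why: Oxoammonium oxidation selective for primary alcohols, taking C19 through to the γ-lactone with the C7 hydroxyl (oxidative lactonisation of a 1,4-diol; O9 is silylated so only O7 can close) and stopping at the non-enolisable aldehyde at C2.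

Step 24
Reactants: 34 lactone aldehyde
Product: 35 lactone aldehyde C8 TES ether
Conditions: Et3SiOTf, 2,6-lutidine, CH2Cl2, −40 to 0 °C
Reagents that add atoms: triethylsilyl triflate CC[Si](CC)(CC)OS(=O)(=O)C(F)(F)F
Why: Silyl triflate silylation of the tertiary C8 alcohol, which blocks retro-aldol cleavage of the β-hydroxy lactone in the basic steps that follow.

Step 25
Reactants: 35 lactone aldehyde C8 TES ether; 36 methyl phenyl sulfone
Product: 38 β-hydroxy sulfone (C2 epimers), via lithiated methyl phenyl sulfone 37 (not isolated)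
Conditions: 36, n-BuLi (1.1 equiv), THF, −78 °C; add 35, −78 °C; then H2O
Reagents that add atoms: none
Why: Addition of the sulfonyl carbanion to the aldehyde at −78 °C is much faster than attack on, or enolisation of, the lactone, and both C2 epimers converge in step 26.

Step 26
Reactants: 38 β-hydroxy sulfone
Product: 39 β-keto sulfone (C2 ketone; C3 CH2SO2Ph)
Conditions: Dess–Martin periodinane, NaHCO3, CH2Cl2, rt
Reagents that add atoms: none
Why: Dess–Martin oxidation of the secondary alcohol under non-basic conditions avoids retro-addition of the β-hydroxy sulfone.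

Step 27
Reactants: 39 β-keto sulfone
Product: 40 Z-allylic alcohol (C4 OH)
Conditions: DDQ, CH2Cl2/pH 7 buffer, 0 °C
Reagents that add atoms: none
Why: Oxidative cleavage of the p-methoxybenzyl ether (hydride abstraction, then hydrolysis of the oxocarbenium ion), to which silyl ethers, acetonide and keto sulfone are inert.

Step 28
Reactants: 40 Z-allylic alcohol
Product: 41 Z-allylic bromide (key-step precursor)
Conditions: CBr4, PPh3, CH2Cl2, −20 °C
Reagents that add atoms: carbon tetrabromide BrC(Br)(Br)Br
Why: Appel bromination, a neutral SN2 displacement at the primary allylic carbon that keeps the Z geometry and does not deprotonate the keto sulfone.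

Step 29
Reactants: 41 Z-allylic bromide
Product: 43 ring B ketone with C3 phenylsulfonyl group (C3 epimers), via caesium carbanion 42 (not isolated)
Conditions: Cs2CO3 (5 equiv), MeCN, 45 °C, syringe-pump addition of 41 to about 1 mM
Reagents that add atoms: none
Why: Cs2CO3 removes the doubly activated C3–H (between the C2 ketone and the sulfonyl group) and the soft carbanion 42 displaces bromide at the primary allylic C4 in an intramolecular SN2 reaction, forming C3–C4. The closest known reaction type is the intramolecular alkylation of sulfone-stabilised carbanions with allylic halides used to close ten-membered and larger carbocycles. Ring B closes in a 10-exo-tet mode; quaternary C1 leaves C3 as the only enolisable position of the ketone, and the Z alkene, ring A and the lactone cut down the rotatable bonds between the reacting ends. The new C3 stereocentre is not controlled and need not be, since the sulfonyl group is removed in step 30. The step needs C- over O-alkylation and SN2 over SN2′, which the soft carbanion and the unhindered primary C4 should secure, and ring closure over dimerisation, which slow addition at high dilution secures; the mild base should leave the lactone C17–H untouched.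

Step 30
Reactants: 43 ring B ketone with C3 phenylsulfonyl group
Product: 44 ring B C2 ketone (C3 CH2)
Conditions: SmI2 (3 equiv), THF/MeOH, −78 °C
Reagents that add atoms: none
Why: Single-electron reductive cleavage of the α-sulfonyl ketone C–S bond gives a samarium enolate that methanol protonates, which removes the C3 stereocentre.

Step 31
Reactants: 44 ring B C2 ketone
Product: 45 C2 alcohol (2R)
Conditions: (S)-2-methyl-CBS-oxazaborolidine (20 mol %), catecholborane, toluene, −40 to −20 °C
Reagents that add atoms: none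
Why: Corey–Bakshi–Shibata reduction, in which quaternary C1 acts as the large and C3H2 as the small ketone substituent so the (S)-oxazaborolidine should deliver hydride to give the 2R alcohol under reagent control, and catecholborane at low temperature spares the alkenes and the lactone.

Step 32
Reactants: 45 C2 alcohol
Product: 46 2,8,9-triol acetonide
Conditions: HF·pyridine, THF, rt to 40 °C
Reagents that add atoms: none
Why: Fluoride cleavage of the tertiary TES and the hindered secondary TBS ether under weakly acidic conditions that leave the acetonide and lactone intact and cannot trigger retro-aldol.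

Step 33
Reactants: 46 2,8,9-triol acetonide
Product: 47 2,9-diacetate acetonide
Conditions: Ac2O, DMAP, pyridine, CH2Cl2, rt
Reagents that add atoms: acetic anhydride CC(=O)OC(C)=O
Why: DMAP-catalysed acetylation of the two secondary alcohols, the tertiary C8 hydroxyl being left free for steric reasons.

Step 34
Reactants: 47 2,9-diacetate acetonide
Product: 48 CNP0146024.1 (target)
Conditions: AcOH/H2O (4:1), 40 °C
Reagents that add atoms: none
Why: Acid-catalysed hydrolysis of the isopropylidene acetal releases the 11,12-diol, and the acetates and the lactone survive aqueous acetic acid.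

**Compound list**

1 | pent-1-en-3-one | CCC(=O)C=C | starting material
2 | (Z)-3-(triisopropylsilyloxy)penta-1,3-diene | C/C=C(O[Si](C(C)C)(C(C)C)C(C)C)/C=C | intermediate
3 | ethyl (E)-3-methyl-4-oxobut-2-enoate | CCOC(=O)/C=C(\C)C=O | starting material
4 | ring A adduct: ethyl 6-formyl-2,6-dimethyl-3-(triisopropylsilyloxy)cyclohex-3-ene-1-carboxylate (formyl trans to ester; both methyls cis to ester) | CCOC(=O)[C@H]1[C@@H](C)C(O[Si](C(C)C)(C(C)C)C(C)C)=CC[C@]1(C)C=O | intermediate
5 | ring A primary alcohol: 6-(hydroxymethyl) analogue of 4 | CCOC(=O)[C@H]1[C@@H](C)C(O[Si](C(C)C)(C(C)C)C(C)C)=CC[C@]1(C)CO | intermediate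
6 | ring A C2 silyl ether: 6-(tert-butyldimethylsilyloxymethyl) analogue of 4 | CCOC(=O)[C@H]1[C@@H](C)C(O[Si](C(C)C)(C(C)C)C(C)C)=CC[C@]1(C)CO[Si](C)(C)C(C)(C)C | intermediate
7 | ring A enone: ethyl 6-(tert-butyldimethylsilyloxymethyl)-2,6-dimethyl-3-oxocyclohex-4-ene-1-carboxylate | CCOC(=O)[C@H]1[C@@H](C)C(=O)C=C[C@]1(C)CO[Si](C)(C)C(C)(C)C | intermediate
8 | potassium dienolate of 7 (C11=C12 enolate) | CCOC(=O)[C@H]1C(C)=C([O-])C=C[C@]1(C)CO[Si](C)(C)C(C)(C)C.[K+] | intermediate (not isolated)
9 | ring A dienyl triflate: ethyl 6-(tert-butyldimethylsilyloxymethyl)-2,6-dimethyl-3-(trifluoromethylsulfonyloxy)cyclohexa-2,4-diene-1-carboxylate | CCOC(=O)[C@H]1C(C)=C(OS(=O)(=O)C(F)(F)F)C=C[C@]1(C)CO[Si](C)(C)C(C)(C)C | intermediate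
10 | ring A diene: ethyl 6-(tert-butyldimethylsilyloxymethyl)-2,6-dimethylcyclohexa-2,4-diene-1-carboxylate (ester trans to CH2OTBS) | CCOC(=O)[C@H]1C(C)=CC=C[C@]1(C)CO[Si](C)(C)C(C)(C)C | intermediate
11 | ring A cis-diol: ethyl 6-(tert-butyldimethylsilyloxymethyl)-2,3-dihydroxy-2,6-dimethylcyclohex-4-ene-1-carboxylate (both hydroxyls trans to ester) | CCOC(=O)[C@H]1[C@](C)(O)[C@H](O)C=C[C@]1(C)CO[Si](C)(C)C(C)(C)C | intermediate
12 | ring A acetonide ester (isopropylidene acetal of 11) | CCOC(=O)[C@H]1[C@]2(C)OC(C)(C)O[C@@H]2C=C[C@]1(C)CO[Si](C)(C)C(C)(C)C | intermediate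
13 | ring A C9 alcohol: [6-(tert-butyldimethylsilyloxymethyl)-2,2,6,7a-tetramethyl-3a,6,7,7a-tetrahydro-1,3-benzodioxol-7-yl]methanol | OC[C@H]1[C@]2(C)OC(C)(C)O[C@@H]2C=C[C@]1(C)CO[Si](C)(C)C(C)(C)C | intermediate
14 | ring A C9 aldehyde: 7-carbaldehyde corresponding to 13 | O=C[C@H]1[C@]2(C)OC(C)(C)O[C@@H]2C=C[C@]1(C)CO[Si](C)(C)C(C)(C)C | intermediate
15 | diethyl (S)-malate | CCOC(=O)C[C@H](O)C(=O)OCC | starting material
16 | dilithium alkoxide enolate of 15 | CCOC([O-])=C[C@H]([O-])C(=O)OCC.[Li+].[Li+] | intermediate (not isolated)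
17 | diethyl (2S,3R)-2-hydroxy-3-methylbutanedioate | CCOC(=O)[C@H](C)[C@H](O)C(=O)OCC | intermediate
18 | (2S,3R)-2-hydroxy-3-methylbutanedioic acid | OC(=O)[C@H](C)[C@H](O)C(=O)O | intermediate
19 | cis-dioxolanone acid: 2-(cis-2-tert-butyl-5-oxo-1,3-dioxolan-4-yl)propanoic acid | OC(=O)[C@H](C)[C@@H]1O[C@H](C(C)(C)C)OC1=O | intermediate
20 | cis-dioxolanone alcohol: cis-2-tert-butyl-5-(1-hydroxypropan-2-yl)-1,3-dioxolan-4-one | OC[C@H](C)[C@@H]1O[C@H](C(C)(C)C)OC1=O | intermediate
21 | cis-dioxolanone C19 silyl ether (TBS ether of 20) | CC(C)(C)[Si](C)(C)OC[C@H](C)[C@@H]1O[C@H](C(C)(C)C)OC1=O | intermediate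
22 | prop-2-yn-1-ol | C#CCO | starting material
23 | alkenylmagnesium bromide: (Z)-BrMgCH=C(CH3)CH2OMgBr | Br[Mg]OC/C(C)=C\[Mg]Br | intermediate (not isolated)
24 | (Z)-3-iodo-2-methylprop-2-en-1-ol | OC/C(C)=C\I | intermediate
25 | (Z)-1-iodo-3-(4-methoxybenzyloxy)-2-methylprop-1-ene | COc1ccc(COC/C(C)=C\I)cc1 | intermediate
26 | lithium enolate of 21 | CC(C)(C)[Si](C)(C)OC[C@H](C)C1=C([O-])O[C@@H](C(C)(C)C)O1.[Li+] | intermediate (not isolated)
27 | lithium aldolate (C9 alkoxide; dioxolanone with quaternary C8) | [Li+].[O-][C@H]([C@H]1[C@]2(C)OC(C)(C)O[C@@H]2C=C[C@]1(C)CO[Si](C)(C)C(C)(C)C)[C@]2(O[C@H](C(C)(C)C)OC2=O)[C@@H](C)CO[Si](C)(C)C(C)(C)C | intermediate (not isolated)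
28 | aldol product as C9 TBS ether | CC(C)(C)[Si](C)(C)O[C@H]([C@H]1[C@]2(C)OC(C)(C)O[C@@H]2C=C[C@]1(C)CO[Si](C)(C)C(C)(C)C)[C@]2(O[C@H](C(C)(C)C)OC2=O)[C@@H](C)CO[Si](C)(C)C(C)(C)C | intermediate
29 | alkenyllithium: (Z)-LiCH=C(CH3)CH2OPMB | COc1ccc(COC/C(C)=C\[Li])cc1 | intermediate (not isolated)
30 | lithium hemiketal (alkenyl adduct at C7 of the dioxolanone; C7 epimers) | [Li+].CC(C)(C)[Si](C)(C)O[C@H]([C@H]1[C@]2(C)OC(C)(C)O[C@@H]2C=C[C@]1(C)CO[Si](C)(C)C(C)(C)C)[C@]2(O[C@H](C(C)(C)C)OC2([O-])/C=C(C)\COCc1ccc(OC)cc1)[C@@H](C)CO[Si](C)(C)C(C)(C)C | intermediate (not isolated)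
31 | α-hydroxy Z-enone (C7 ketone; C8 OH; C9 OTBS; C2 and C19 CH2OTBS; C4 OPMB) | CC(C)(C)[Si](C)(C)O[C@H]([C@H]1[C@]2(C)OC(C)(C)O[C@@H]2C=C[C@]1(C)CO[Si](C)(C)C(C)(C)C)[C@](O)([C@@H](C)CO[Si](C)(C)C(C)(C)C)C(=O)/C=C(C)\COCc1ccc(OC)cc1 | intermediate
32 | 7,8-diol (C7 alcohol from 31) | CC(C)(C)[Si](C)(C)O[C@H]([C@H]1[C@]2(C)OC(C)(C)O[C@@H]2C=C[C@]1(C)CO[Si](C)(C)C(C)(C)C)[C@](O)([C@@H](C)CO[Si](C)(C)C(C)(C)C)[C@@H](O)/C=C(C)\COCc1ccc(OC)cc1 | intermediate
33 | tetraol (C2, C7, C8 and C19 hydroxyls free; C9 OTBS) | CC(C)(C)[Si](C)(C)O[C@H]([C@H]1[C@]2(C)OC(C)(C)O[C@@H]2C=C[C@]1(C)CO)[C@](O)([C@@H](C)CO)[C@@H](O)/C=C(C)\COCc1ccc(OC)cc1 | intermediate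
34 | lactone aldehyde (C19–O7 γ-lactone; C2 CHO; C8 OH; C9 OTBS; C4 OPMB) | CC(C)(C)[Si](C)(C)O[C@H]([C@H]1[C@]2(C)OC(C)(C)O[C@@H]2C=C[C@]1(C)C=O)[C@]2(O)[C@@H](C)C(=O)O[C@H]2/C=C(C)\COCc1ccc(OC)cc1 | intermediate
35 | lactone aldehyde C8 TES ether | CC(C)(C)[Si](C)(C)O[C@H]([C@H]1[C@]2(C)OC(C)(C)O[C@@H]2C=C[C@]1(C)C=O)[C@]2(O[Si](CC)(CC)CC)[C@@H](C)C(=O)O[C@H]2/C=C(C)\COCc1ccc(OC)cc1 | intermediate
36 | methyl phenyl sulfone | CS(=O)(=O)c1ccccc1 | starting material
37 | lithiated methyl phenyl sulfone | [Li]CS(=O)(=O)c1ccccc1 | intermediate (not isolated)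
38 | β-hydroxy sulfone (C2 carbinol epimers; C3 CH2SO2Ph) | CC(C)(C)[Si](C)(C)O[C@H]([C@H]1[C@]2(C)OC(C)(C)O[C@@H]2C=C[C@]1(C)C(O)CS(=O)(=O)c1ccccc1)[C@]2(O[Si](CC)(CC)CC)[C@@H](C)C(=O)O[C@H]2/C=C(C)\COCc1ccc(OC)cc1 | intermediate
39 | β-keto sulfone (C2 ketone; C4 OPMB) | CC(C)(C)[Si](C)(C)O[C@H]([C@H]1[C@]2(C)OC(C)(C)O[C@@H]2C=C[C@]1(C)C(=O)CS(=O)(=O)c1ccccc1)[C@]2(O[Si](CC)(CC)CC)[C@@H](C)C(=O)O[C@H]2/C=C(C)\COCc1ccc(OC)cc1 | intermediate
40 | Z-allylic alcohol (C4 OH) | CC(C)(C)[Si](C)(C)O[C@H]([C@H]1[C@]2(C)OC(C)(C)O[C@@H]2C=C[C@]1(C)C(=O)CS(=O)(=O)c1ccccc1)[C@]2(O[Si](CC)(CC)CC)[C@@H](C)C(=O)O[C@H]2/C=C(C)\CO | intermediate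
41 | Z-allylic bromide: C2 keto sulfone with C4 bromide, ring A acetonide, complete lactone, C8 OTES, C9 OTBS (key-step precursor) | CC(C)(C)[Si](C)(C)O[C@H]([C@H]1[C@]2(C)OC(C)(C)O[C@@H]2C=C[C@]1(C)C(=O)CS(=O)(=O)c1ccccc1)[C@]2(O[Si](CC)(CC)CC)[C@@H](C)C(=O)O[C@H]2/C=C(C)\CBr | intermediate
42 | caesium carbanion of 41 (C3 anion) | [Cs+].CC(C)(C)[Si](C)(C)O[C@H]([C@H]1[C@]2(C)OC(C)(C)O[C@@H]2C=C[C@]1(C)C(=O)[CH-]S(=O)(=O)c1ccccc1)[C@]2(O[Si](CC)(CC)CC)[C@@H](C)C(=O)O[C@H]2/C=C(C)\CBr | intermediate (not isolated)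
43 | ring B C2 ketone with C3 phenylsulfonyl group (C3 epimers; key-step product) | CC(C)(C)[Si](C)(C)O[C@@H]1[C@H]2[C@]3(C)OC(C)(C)O[C@@H]3C=C[C@]2(C)C(=O)C(S(=O)(=O)c2ccccc2)C/C(C)=C\[C@@H]2OC(=O)[C@H](C)[C@]21O[Si](CC)(CC)CC | intermediate
44 | ring B C2 ketone (C3 CH2) | CC(C)(C)[Si](C)(C)O[C@@H]1[C@H]2[C@]3(C)OC(C)(C)O[C@@H]3C=C[C@]2(C)C(=O)CC/C(C)=C\[C@@H]2OC(=O)[C@H](C)[C@]21O[Si](CC)(CC)CC | intermediate
45 | C2 alcohol (2R; C8 OTES; C9 OTBS) | CC(C)(C)[Si](C)(C)O[C@@H]1[C@H]2[C@]3(C)OC(C)(C)O[C@@H]3C=C[C@]2(C)[C@H](O)CC/C(C)=C\[C@@H]2OC(=O)[C@H](C)[C@]21O[Si](CC)(CC)CC | intermediate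
46 | 2,8,9-triol acetonide | O[C@@H]1[C@H]2[C@]3(C)OC(C)(C)O[C@@H]3C=C[C@]2(C)[C@H](O)CC/C(C)=C\[C@@H]2OC(=O)[C@H](C)[C@]21O | intermediate
47 | 2,9-diacetate acetonide | CC(=O)O[C@@H]1[C@H]2[C@]3(C)OC(C)(C)O[C@@H]3C=C[C@]2(C)[C@H](OC(C)=O)CC/C(C)=C\[C@@H]2OC(=O)[C@H](C)[C@]21O | intermediate
48 | CNP0146024.1 | CC(=O)O[C@@H]1[C@H]2[C@](C)(O)[C@H](O)C=C[C@]2(C)[C@H](OC(C)=O)CC/C(C)=C\[C@@H]2OC(=O)[C@H](C)[C@]21O | target

**Step count and risks**

Total: 34 steps. Longest linear sequence: 27 steps (steps 1–11, then 19–34).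

Steps most likely to fail:

1. Step 29 (ring B closure). Intermolecular alkylation to dimers and oligomers, O-alkylation, or slow closure against transannular strain while the allylic bromide decomposes. Fallback: setting out from allylic alcohol 40, acylation with methyl chloroformate and pyridine gives the allylic methyl carbonate F1. F1 is ionised by Pd(PPh3)4 (zerovalent palladium, with dppe) in THF at high dilution; the methoxide released deprotonates the keto sulfone, and the carbanion attacks the less hindered C4 terminus of the π-allyl complex (Tsuji–Trost macrocyclisation under neutral conditions). This rejoins the route at 43.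

2. Step 19 (dioxolanone aldol). Proton transfer from the hindered aldehyde 14 to the enolate instead of addition, retro-aldol before silylation, or poor facial selectivity at C9. Fallback: setting out from 14, Pinnick oxidation (NaClO2, NaH2PO4, 2-methylbut-2-ene) gives the ring A carboxylic acid F2, which 1-chloro-N,N,2-trimethylprop-1-en-1-amine converts under neutral conditions into the acid chloride F3. C-acylation of lithium enolate 26, again trans to the tert-butyl group, gives the β-keto dioxolanone F4. Its C9 ketone is reduced with NaBH4 in MeOH at −78 °C (non-chelating conditions, hydride anti to the C8–O bond with the two carbonyl dipoles opposed) to the C9 alcohol F5. Silylation with t-BuMe2SiOTf and 2,6-lutidine rejoins the route at 28.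

3. Step 20 (alkenyllithium acyl substitution). No addition at the congested C7 carbonyl, a second addition after premature collapse of the hemiketal, or Z to E isomerisation of the enone. Fallback: setting out from 28, i-Bu2AlH at −78 °C followed by mild acidic work-up (loss of pivalaldehyde) gives the α-hydroxy aldehyde F6. Chromium-mediated coupling with iodide 25 (CrCl2, catalytic NiCl2, DMF; Nozaki–Hiyama–Kishi reaction, which tolerates the free hydroxyl and keeps the Z geometry) gives the allylic alcohols F7 as C7 epimers. MnO2 oxidation of the allylic alcohol rejoins the route at 31.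

Further compounds
F1 | step 29 | allylic methyl carbonate of 40 (C4 OCO2CH3) | CC(C)(C)[Si](C)(C)O[C@H]([C@H]1[C@]2(C)OC(C)(C)O[C@@H]2C=C[C@]1(C)C(=O)CS(=O)(=O)c1ccccc1)[C@]2(O[Si](CC)(CC)CC)[C@@H](C)C(=O)O[C@H]2/C=C(C)\COC(=O)OC
F2 | step 19 | ring A C9 carboxylic acid | OC(=O)[C@H]1[C@]2(C)OC(C)(C)O[C@@H]2C=C[C@]1(C)CO[Si](C)(C)C(C)(C)C
F3 | step 19 | ring A C9 acid chloride | ClC(=O)[C@H]1[C@]2(C)OC(C)(C)O[C@@H]2C=C[C@]1(C)CO[Si](C)(C)C(C)(C)C
F4 | step 19 | β-keto dioxolanone (C9 ketone; quaternary C8) | O=C([C@H]1[C@]2(C)OC(C)(C)O[C@@H]2C=C[C@]1(C)CO[Si](C)(C)C(C)(C)C)[C@]2(O[C@H](C(C)(C)C)OC2=O)[C@@H](C)CO[Si](C)(C)C(C)(C)C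
F5 | step 19 | C9 alcohol of the aldol product (free hydroxyl) | O[C@H]([C@H]1[C@]2(C)OC(C)(C)O[C@@H]2C=C[C@]1(C)CO[Si](C)(C)C(C)(C)C)[C@]2(O[C@H](C(C)(C)C)OC2=O)[C@@H](C)CO[Si](C)(C)C(C)(C)C
F6 | step 20 | α-hydroxy aldehyde (C7 CHO; C8 OH) | CC(C)(C)[Si](C)(C)O[C@H]([C@H]1[C@]2(C)OC(C)(C)O[C@@H]2C=C[C@]1(C)CO[Si](C)(C)C(C)(C)C)[C@](O)([C@@H](C)CO[Si](C)(C)C(C)(C)C)C=O
F7 | step 20 | Z-allylic alcohols (C7 epimers) | CC(C)(C)[Si](C)(C)O[C@H]([C@H]1[C@]2(C)OC(C)(C)O[C@@H]2C=C[C@]1(C)CO[Si](C)(C)C(C)(C)C)[C@](O)([C@@H](C)CO[Si](C)(C)C(C)(C)C)C(O)/C=C(C)\COCc1ccc(OC)cc1
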